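**Retrosynthetic overview**
- The target is cut at C5–C6 (allyl–alkenyl bond): a left allylic chloride (C1–C5, carrying the (S)-acetate and the 3E alkene) is joined to a (1E,3E)-dienylzirconium made from a right-hand enyne (C6–C11).
- The left fragment comes from (E)-selective allylic hydroxylation and chlorination of a prenyl-type acetate. Its (S)-alcohol comes from a Ti-BINOL carbonyl-ene reaction of 3-methylbut-2-enal with 3-methylidene-2,3-dihydrofuran, which forms C1–C2 and the only stereocentre in one step.
- Key step: 3-methylidene-2,3-dihydrofuran is made from furan-3-carbaldehyde by reductive transposition of its tosylhydrazone, which breaks the aromaticity of the furan; the ring re-aromatises in the ene reaction.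
- The right fragment comes from copper-catalysed coupling of furan-3-ylmethylmagnesium chloride with the allylic chloride of (2E)-3-methylpent-2-en-4-yn-1-ol.
- Rings: none is built. Both furans are bought; the left one is dearomatised in step 2 and restored in step 3, the right one is carried unchanged.

Assumption: the (S) sense with (S)-BINOL in step 3 is assigned by analogy with Ti-BINOL allylation and ene reactions; if Mosher analysis shows the opposite, (R)-BINOL is used with no other change.

**Route**

Step 1
Reactants: 1 furan-3-carbaldehyde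
Product: 2 N'-[(E)-furan-3-ylmethylidene]-4-methylbenzenesulfonohydrazide
Conditions: TsNHNH2 (1.0 equiv), MeOH, rt; product crystallises
Reagents that add atoms: 4-methylbenzenesulfonohydrazide (tosylhydrazide), Cc1ccc(cc1)S(=O)(=O)NN
Why: Hydrazone condensation of an unhindered aldehyde is fast and clean, and no stereocentre is involved.

Step 2
Reactants: 2 N'-[(E)-furan-3-ylmethylidene]-4-methylbenzenesulfonohydrazide
Product: 5 3-methylidene-2,3-dihydrofuran, via N-boryl tosylhydrazide 3 (not isolated), via furan-3-ylmethyl diazene 4 (not isolated)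
Conditions: catecholborane (1.2 equiv), CH2Cl2, 0 °C; then NaOAc·3H2O, 0 °C to rt; vacuum transfer, kept as a cold CH2Cl2 solution over K2CO3
Reagents that add atoms: none
Why: This is a tosylhydrazone reduction with 1,3-transposition (Kabalka-type hydride reduction, loss of sulfinate, then retro-ene loss of N2 from the monoalkyl diazene, the pathway by which Kishner reduction of furaldehyde hydrazones gives methylene-dihydrofurans): the N–H hydrogen is delivered to ring C2 through a six-membered transition state as N2 leaves, so the weakly aromatic furan becomes its non-aromatic exocyclic-methylene isomer, which the acetate buffer and low temperature keep from re-aromatising.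

Step 3
Reactants: 5 3-methylidene-2,3-dihydrofuran (1.5 equiv); 6 3-methylbut-2-enal
Product: 7 (2S)-1-(furan-3-yl)-4-methylpent-3-en-2-ol
Conditions: Ti(OiPr)4 (10 mol %), (S)-BINOL (20 mol %), 4 Å MS, CH2Cl2, −20 °C
Reagents that add atoms: none
Why: This is a Lewis-acid-catalysed carbonyl-ene reaction (Keck/Mikami-type Ti-BINOL catalysis) driven by re-aromatisation: the exocyclic CH2 attacks the titanium-bound aldehyde carbon while the C2–H moves to oxygen, giving the 3-furylmethyl carbinol connectivity that 3-furylmethyl organometallics do not give (they attack through ring C2), and the (S)-BINOL complex shields one aldehyde face so the new stereocentre forms as (S).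

Step 4
Reactants: 7 (2S)-1-(furan-3-yl)-4-methylpent-3-en-2-ol
Product: 8 (2S)-1-(furan-3-yl)-4-methylpent-3-en-2-yl acetate
Conditions: Ac2O, pyridine, DMAP (cat.), CH2Cl2, 0 °C to rt
Reagents that add atoms: acetic anhydride, CC(=O)OC(C)=O
Why: DMAP-catalysed O-acylation occurs at oxygen only, so the stereocentre is retained.

Step 5
Reactants: 8 (2S)-1-(furan-3-yl)-4-methylpent-3-en-2-yl acetate
Product: 9 (2S,3E)-1-(furan-3-yl)-5-hydroxy-4-methylpent-3-en-2-yl acetate
Conditions: SeO2 (0.3 equiv), t-BuOOH (3 equiv), salicylic acid (0.1 equiv), CH2Cl2, 0 °C to rt; stopped at about 70 % conversion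
Reagents that add atoms: selenium dioxide, O=[Se]=O (transfers the oxygen); tert-butyl hydroperoxide, CC(C)(C)OO (terminal oxygen source)
Why: Riley/Sharpless allylic oxidation (ene reaction then [2,3]-sigmatropic shift) hydroxylates the (E)-methyl on the more substituted carbon of a gem-dimethyl alkene, which sets the 3E geometry, while the acetate-bearing C2 on the less substituted end and the 3-alkylfuran are left alone under catalytic conditions.

Step 6
Reactants: 9 (2S,3E)-1-(furan-3-yl)-5-hydroxy-4-methylpent-3-en-2-yl acetate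
Product: 11 (2S,3E)-5-chloro-1-(furan-3-yl)-4-methylpent-3-en-2-yl acetate, via allylic mesylate 10 (not isolated)
Conditions: MsCl, 2,4,6-collidine, LiCl, DMF, 0 °C
Reagents that add atoms: lithium chloride, [Li+].[Cl-]; methanesulfonyl chloride, CS(=O)(=O)Cl (chloride source only)
Why: Collington–Meyers chlorination displaces the primary allylic mesylate by chloride in an SN2 reaction under buffered conditions, so there is no allylic transposition or E/Z change and the secondary acetate and stereocentre are untouched.

Step 7
Reactants: 12 furan-3-ylmethanol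
Product: 14 3-(chloromethyl)furan, via furan-3-ylmethyl mesylate 13 (not isolated)
Conditions: MsCl, 2,4,6-collidine, LiCl, DMF, 0 °C; pentane extraction, used at once
Reagents that add atoms: lithium chloride, [Li+].[Cl-]; methanesulfonyl chloride, CS(=O)(=O)Cl (chloride source only)
Why: The same mesylation and SN2 chloride displacement is used because its buffered conditions avoid the acid-induced polymerisation of furylmethyl halides.

Step 8
Reactants: 15 (2E)-3-methylpent-2-en-4-yn-1-ol
Product: 17 (3E)-5-chloro-3-methylpent-3-en-1-yne, via enynyl mesylate 16 (not isolated)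
Conditions: MsCl, 2,4,6-collidine, LiCl, DMF, 0 °C
Reagents that add atoms: lithium chloride, [Li+].[Cl-]; methanesulfonyl chloride, CS(=O)(=O)Cl (chloride source only)
Why: SN2 displacement of the primary allylic mesylate by chloride keeps the (E)-alkene that later becomes the 8E bond.

Step 9
Reactants: 14 3-(chloromethyl)furan (1.3 equiv); 17 (3E)-5-chloro-3-methylpent-3-en-1-yne
Product: 19 3-[(3E)-4-methylhex-3-en-5-yn-1-yl]furan, via furan-3-ylmethylmagnesium chloride 18 (not isolated)
Conditions: Mg, THF, 0 °C (slow addition of 14); then 17, Li2CuCl4 (3 mol %), THF, −78 to −30 °C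
Reagents that add atoms: none
Why: Kochi-type copper-catalysed Grignard allylic alkylation delivers the furylmethyl group through its CH2 carbon to the primary α-carbon of the γ,γ-disubstituted allylic chloride (SN2, alkene geometry kept), and at −78 °C the coupling outruns deprotonation of the terminal alkyne.

Step 10
Reactants: 19 3-[(3E)-4-methylhex-3-en-5-yn-1-yl]furan; 11 (2S,3E)-5-chloro-1-(furan-3-yl)-4-methylpent-3-en-2-yl acetate (0.95 equiv)
Product: 21 (2S,3E,6E,8E)-1,11-di(furan-3-yl)-4,8-dimethylundeca-3,6,8-trien-2-yl acetate (CNP0230518.1), via dienylzirconocene chloride 20 (not isolated)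
Conditions: Cp2Zr(H)Cl (1.05 equiv), THF, rt, 30 min; then 11, Pd(PPh3)4 (5 mol %), THF, 0 °C to rt
Reagents that add atoms: none
Why: Schwartz hydrozirconation (syn addition, zirconium on the terminal carbon, giving the 6E bond) is followed by Negishi-type palladium-catalysed alkenyl–allyl cross-coupling, in which oxidative addition takes the primary allylic chloride much faster than the secondary allylic acetate, bond formation occurs at the primary allyl terminus with retention of both alkene geometries, and the C2 stereocentre lies outside the π-allyl unit.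

**Compound list**
1 | furan-3-carbaldehyde | O=Cc1ccoc1 | starting material
2 | N'-[(E)-furan-3-ylmethylidene]-4-methylbenzenesulfonohydrazide | Cc1ccc(cc1)S(=O)(=O)N/N=C/c1ccoc1 | intermediate
3 | N'-(1,3,2-benzodioxaborol-2-yl)-N'-(furan-3-ylmethyl)-4-methylbenzenesulfonohydrazide | Cc1ccc(cc1)S(=O)(=O)NN(Cc1ccoc1)B1Oc2ccccc2O1 | intermediate
4 | (furan-3-ylmethyl)diazene | N=NCc1ccoc1 | intermediate
5 | 3-methylidene-2,3-dihydrofuran | C=C1COC=C1 | intermediate
6 | 3-methylbut-2-enal | CC(C)=CC=O | starting material
7 | (2S)-1-(furan-3-yl)-4-methylpent-3-en-2-ol | O[C@H](C=C(C)C)Cc1ccoc1 | intermediate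
8 | (2S)-1-(furan-3-yl)-4-methylpent-3-en-2-yl acetate | CC(=O)O[C@H](C=C(C)C)Cc1ccoc1 | intermediate
9 | (2S,3E)-1-(furan-3-yl)-5-hydroxy-4-methylpent-3-en-2-yl acetate | CC(=O)O[C@H](/C=C(\C)CO)Cc1ccoc1 | intermediate
10 | (2S,3E)-1-(furan-3-yl)-4-methyl-5-[(methylsulfonyl)oxy]pent-3-en-2-yl acetate | CC(=O)O[C@H](/C=C(\C)COS(C)(=O)=O)Cc1ccoc1 | intermediate
11 | (2S,3E)-5-chloro-1-(furan-3-yl)-4-methylpent-3-en-2-yl acetate | CC(=O)O[C@H](/C=C(\C)CCl)Cc1ccoc1 | intermediate
12 | furan-3-ylmethanol | OCc1ccoc1 | starting material
13 | furan-3-ylmethyl methanesulfonate | CS(=O)(=O)OCc1ccoc1 | intermediate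
14 | 3-(chloromethyl)furan | ClCc1ccoc1 | intermediate
15 | (2E)-3-methylpent-2-en-4-yn-1-ol | C#C/C(C)=C/CO | starting material
16 | (2E)-3-methylpent-2-en-4-yn-1-yl methanesulfonate | C#C/C(C)=C/COS(C)(=O)=O | intermediate
17 | (3E)-5-chloro-3-methylpent-3-en-1-yne | C#C/C(C)=C/CCl | intermediate
18 | (furan-3-ylmethyl)magnesium chloride | Cl[Mg]Cc1ccoc1 | intermediate
19 | 3-[(3E)-4-methylhex-3-en-5-yn-1-yl]furan | C#C/C(C)=C/CCc1ccoc1 | intermediate
20 | chlorobis(cyclopentadienyl)[(1E,3E)-6-(furan-3-yl)-3-methylhexa-1,3-dien-1-yl]zirconium | Cl[Zr](/C=C/C(C)=C/CCc1ccoc1)(C1C=CC=C1)C1C=CC=C1 | intermediate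
21 | (2S,3E,6E,8E)-1,11-di(furan-3-yl)-4,8-dimethylundeca-3,6,8-trien-2-yl acetate | CC(=O)O[C@H](/C=C(\C)C/C=C/C(C)=C/CCc1ccoc1)Cc1ccoc1 | target

**Step count**
Total: 10 steps. Longest linear sequence: 7 steps (steps 1, 2, 3, 4, 5, 6, 10); the right fragment (steps 7, 8, 9) is made in parallel.

**Steps most likely to fail, with fallbacks**

Step 3 is the first risk: the Ti-BINOL ene reaction has not been shown on a β,β-disubstituted enal with this ene, so conversion or ee may be low. The fallback sets out from 5 and 6 and runs the ene reaction without chiral control (thermally, or with Ti(OiPr)4 and racemic BINOL) to racemic 1-(furan-3-yl)-4-methylpent-3-en-2-ol F1. Dess–Martin oxidation gives 1-(furan-3-yl)-4-methylpent-3-en-2-one F2. Corey–Bakshi–Shibata reduction ((R)-Me-CBS, BH3·SMe2, −30 °C, with the alkenyl group as the large substituent) then sets the stereocentre and comes back to the route at 7.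

Step 5 is the second risk: SeO2 may attack the furan, over-oxidise to the enal, or give a low yield. The fallback puts the chlorine in before the ene reaction. The isoprene-derived C5 unit (2E)-4-chloro-3-methylbut-2-en-1-yl acetate is methanolysed (MeOH, cat. HCl, 0 °C) to (2E)-4-chloro-3-methylbut-2-en-1-ol F3 and oxidised with MnO2 to (2E)-4-chloro-3-methylbut-2-enal F4. Setting out from 5, the step 3 conditions are applied to F4 in place of 6 to give (2S,3E)-5-chloro-1-(furan-3-yl)-4-methylpent-3-en-2-ol F5. Acetylation as in step 4 comes back to the route at 11, so steps 5 and 6 are not needed.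

Step 10 is the third risk: zerovalent palladium may ionise the secondary allylic acetate of 11, or E/Z leakage may occur in the π-allyl unit. The fallback joins the chain before the stereocentre exists:
- It sets out from 19 (through 20) and couples under the same Pd(PPh3)4 conditions with achiral (2E)-4-chloro-3-methylbut-2-en-1-yl acetate, giving (2E,5E,7E)-10-(furan-3-yl)-3,7-dimethyldeca-2,5,7-trien-1-yl acetate F6.
- K2CO3/MeOH gives (2E,5E,7E)-10-(furan-3-yl)-3,7-dimethyldeca-2,5,7-trien-1-ol F7, and MnO2 gives (2E,5E,7E)-10-(furan-3-yl)-3,7-dimethyldeca-2,5,7-trienal F8.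
- The ene reaction of F8 with 5 under the step 3 conditions gives (2S,3E,6E,8E)-1,11-di(furan-3-yl)-4,8-dimethylundeca-3,6,8-trien-2-ol F9.
- Acetylation as in step 4 comes back to the route at 21.

Further compounds
F1 | step 3 | racemic 1-(furan-3-yl)-4-methylpent-3-en-2-ol | OC(C=C(C)C)Cc1ccoc1
F2 | step 3 | 1-(furan-3-yl)-4-methylpent-3-en-2-one | O=C(C=C(C)C)Cc1ccoc1
F3 | step 5 | (2E)-4-chloro-3-methylbut-2-en-1-ol | OC/C=C(\C)CCl
F4 | step 5 | (2E)-4-chloro-3-methylbut-2-enal | O=C/C=C(\C)CCl
F5 | step 5 | (2S,3E)-5-chloro-1-(furan-3-yl)-4-methylpent-3-en-2-ol | O[C@H](/C=C(\C)CCl)Cc1ccoc1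
F6 | step 10 | (2E,5E,7E)-10-(furan-3-yl)-3,7-dimethyldeca-2,5,7-trien-1-yl acetate | CC(=O)OC/C=C(\C)C/C=C/C(C)=C/CCc1ccoc1
F7 | step 10 | (2E,5E,7E)-10-(furan-3-yl)-3,7-dimethyldeca-2,5,7-trien-1-ol | OC/C=C(\C)C/C=C/C(C)=C/CCc1ccoc1
F8 | step 10 | (2E,5E,7E)-10-(furan-3-yl)-3,7-dimethyldeca-2,5,7-trienal | O=C/C=C(\C)C/C=C/C(C)=C/CCc1ccoc1
F9 | step 10 | (2S,3E,6E,8E)-1,11-di(furan-3-yl)-4,8-dimethylundeca-3,6,8-trien-2-ol | O[C@H](/C=C(\C)C/C=C/C(C)=C/CCc1ccoc1)Cc1ccoc1
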